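## Retrosynthetic overview

- 12 ⇐ 11: the last step is regioselective acid hydrolysis of the one strained methoxy group (the one next to the side chain) of a 3-alkyl-2,5-dimethoxyquinone.
- 11 ⇐ 8 + 9 (key, bolder step): Ag(I)/persulfate decarboxylative radical C–H alkylation (Jacobsen–Torssell, Minisci type) of the intact commercial quinone 9. This replaces the usual aryllithium + chiral epoxide route with CAN unmasking.
- 8 ⇐ 5 ⇐ 4 ⇐ 1 + 2: the stereocentre is set by Noyori Ru–(R)-BINAP hydrogenation of β-keto ester 4; the carboxyl carbon is a traceless handle lost as CO2.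
- Rings: no ring is formed. The only ring, the quinone, is bought as 9 and is only C–H-alkylated and then mono-demethylated.

Assumption: the stereocentre in the SMILES is (R) (OAc > CH2-quinone > C13 chain > H); short-lived species 3, 7 and 10 are numbered as non-isolated intermediates; H2 is not listed as an atom-adding reagent because it adds only hydrogen.

## Route

Step 1
Reactants: 1 tetradecanoyl chloride; 2 Meldrum's acid (2,2-dimethyl-1,3-dioxane-4,6-dione)
Product: 4 methyl 3-oxohexadecanoate, via acyl Meldrum's acid 3 (not isolated)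
Conditions: pyridine (2 equiv), CH2Cl2, 0 °C → rt; then MeOH, reflux
Reagents that add atoms: methanol (CO)
Why: C-acylation of Meldrum's acid followed by decarboxylative methanolysis (loss of acetone and CO2) is the standard Oikawa–Yonemitsu β-keto ester synthesis and works well with fatty acyl chlorides.

Step 2
Reactants: 4 methyl 3-oxohexadecanoate
Product: 5 methyl (3R)-3-hydroxyhexadecanoate
Conditions: RuCl2[(R)-BINAP] (0.2 mol%), H2 (50 bar), MeOH, 50 °C
Reagents that add atoms: none
Why: Noyori asymmetric hydrogenation of a β-keto ester; the ester-chelated Ru–(R)-BINAP complex delivers hydrogen to one ketone face and gives the (R)-alcohol (same sense as methyl acetoacetate → methyl (R)-3-hydroxybutanoate, since CH2CO2Me outranks the alkyl chain in both), typically in >97% ee.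

Step 3
Reactants: 5 methyl (3R)-3-hydroxyhexadecanoate
Product: 6 (3R)-3-hydroxyhexadecanoic acid
Conditions: LiOH·H2O, THF/H2O, rt; then 1 M HCl
Reagents that add atoms: lithium hydroxide ([Li+].[OH-])
Why: Plain ester saponification at rt; the carbinol stereocentre is not acidic and is untouched, and the crystalline acid can be recrystallised to upgrade ee.

Step 4
Reactants: 6 (3R)-3-hydroxyhexadecanoic acid
Product: 8 (3R)-3-acetoxyhexadecanoic acid, via mixed acetic anhydride 7 (not isolated)
Conditions: Ac2O (3 equiv), pyridine, rt; then H2O, rt; 1 M HCl work-up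
Reagents that add atoms: acetic anhydride (CC(=O)OC(C)=O); water (O), for hydrolysis of 7
Why: O-acetylation of the secondary alcohol with retention (the C–O bond is not broken); the carboxyl group is transiently a mixed anhydride that water cleaves back to the acid on work-up.

Step 5
Reactants: 8 (3R)-3-acetoxyhexadecanoic acid; 9 2,5-dimethoxy-1,4-benzoquinone
Product: 11 3-[(2R)-2-acetoxypentadecyl]-2,5-dimethoxy-1,4-benzoquinone, via 2-acetoxypentadecyl radical 10 (not isolated)
Conditions: AgNO3 (0.2 equiv), (NH4)2S2O8 (1.5 equiv, slow addition), 9 (3 equiv), MeCN/H2O 1:1, 65 °C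
Reagents that add atoms: none
Why: Jacobsen–Torssell (Minisci-type) decarboxylative alkylation: Ag(I)/persulfate oxidises the carboxylate, CO2 is lost, the nucleophilic primary radical 10 adds to one of the two equivalent C–H positions of 9 and re-oxidation restores the quinone; the stereocentre is β to the radical carbon and is not touched (1,2-acyloxy shift is far slower than trapping by the quinone), and excess 9 suppresses 3,6-dialkylation.

Step 6
Reactants: 11 3-[(2R)-2-acetoxypentadecyl]-2,5-dimethoxy-1,4-benzoquinone
Product: 12 3-[(2R)-2-acetoxypentadecyl]-2-hydroxy-5-methoxy-1,4-benzoquinone (target)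
Conditions: 70% aq. HClO4, 1,4-dioxane, 0 °C → rt, stopped at full conversion
Reagents that add atoms: water (O)
Why: Acid-catalysed addition–elimination hydrolysis of a vinylogous ester; the 2-OMe flanked by the side chain is twisted out of conjugation and hydrolyses first (the known behaviour of 3-alkyl-2,5-dimethoxyquinones), while the unstrained 5-OMe and the secondary acetate react more slowly and the stereocentre is not involved.

## Compound list

1 | tetradecanoyl chloride (myristoyl chloride) | CCCCCCCCCCCCCC(=O)Cl | starting material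
2 | Meldrum's acid (2,2-dimethyl-1,3-dioxane-4,6-dione) | CC1(C)OC(=O)CC(=O)O1 | starting material
3 | 5-(1-hydroxytetradecylidene)-2,2-dimethyl-1,3-dioxane-4,6-dione (acyl Meldrum's acid in its enol form) | CCCCCCCCCCCCCC(O)=C1C(=O)OC(C)(C)OC1=O | intermediate
4 | methyl 3-oxohexadecanoate | CCCCCCCCCCCCCC(=O)CC(=O)OC | intermediate
5 | methyl (3R)-3-hydroxyhexadecanoate | CCCCCCCCCCCCC[C@H](CC(=O)OC)O | intermediate
6 | (3R)-3-hydroxyhexadecanoic acid | CCCCCCCCCCCCC[C@H](CC(=O)O)O | intermediate
7 | acetic (3R)-3-acetoxyhexadecanoic anhydride | CCCCCCCCCCCCC[C@H](CC(=O)OC(C)=O)OC(C)=O | intermediate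
8 | (3R)-3-acetoxyhexadecanoic acid | CCCCCCCCCCCCC[C@H](CC(=O)O)OC(C)=O | intermediate
9 | 2,5-dimethoxy-1,4-benzoquinone | COC1=CC(=O)C(OC)=CC1=O | starting material
10 | 2-acetoxypentadecan-1-yl radical (C2 has the spatial arrangement of 8; formally 2S only because the radical CH2 ranks below the alkyl chain) | CCCCCCCCCCCCC[C@H]([CH2])OC(C)=O | intermediate
11 | 3-[(2R)-2-acetoxypentadecyl]-2,5-dimethoxy-1,4-benzoquinone | CCCCCCCCCCCCC[C@H](CC1=C(OC)C(=O)C=C(OC)C1=O)OC(C)=O | intermediate
12 | 3-[(2R)-2-acetoxypentadecyl]-2-hydroxy-5-methoxy-1,4-benzoquinone | CCCCCCCCCCCCC[C@H](CC1=C(O)C(=O)C=C(OC)C1=O)OC(C)=O | target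

## Step count and risks

Total step count: 6. Longest linear sequence: 6 (1 → 4 → 5 → 6 → 8 → 11 → 12).

**Step 5 (most likely to fail).** The electron-rich, poorly soluble quinone 9 may trap the radical inefficiently, the product can be alkylated a second time, and the acetate sees warm acidic water. The fallback replaces radical addition by a cross-coupling on a masked quinone; it sets out from 8 and comes back at 11. Acid 8 is esterified with N-hydroxyphthalimide (DIC, cat. DMAP, CH2Cl2) to the redox-active ester 1,3-dioxoisoindolin-2-yl (3R)-3-acetoxyhexadecanoate F1. Commercial 1,2,4,5-tetramethoxybenzene is lithiated (n-BuLi, THF, 0 °C) to (2,3,5,6-tetramethoxyphenyl)lithium F2 and transmetalated with ZnCl2 to (2,3,5,6-tetramethoxyphenyl)zinc chloride F3. Nickel-catalysed decarboxylative Negishi-type coupling of F1 and F3 (NiCl2·glyme, 4,4'-di-tert-butyl-2,2'-bipyridine, THF/DMF, rt) gives (2R)-1-(2,3,5,6-tetramethoxyphenyl)pentadecan-2-yl acetate F4. Oxidative demethylation of F4 with CAN (MeCN/H2O, 0 °C) gives 11; the stereocentre is again β to the reacting carbon.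

**Step 6.** The acid may also cleave the secondary acetate, and the freed alcohol could then cyclise onto C2. The fallback differentiates the two oxygens by selective methylation of a dihydroxyquinone instead of selective demethylation of a dimethoxyquinone; it sets out from 8 and comes back at 12. Acid 8 is coupled with H2O2 (DCC, CH2Cl2, 0 °C) to bis[(3R)-3-acetoxyhexadecanoyl] peroxide F5. F5 is decomposed in AcOH at 90 °C in the presence of excess commercial 2,5-dihydroxy-1,4-benzoquinone (Fieser-type peroxide alkylation through radical 10) to give 3-[(2R)-2-acetoxypentadecyl]-2,5-dihydroxy-1,4-benzoquinone F6. F6 is mono-O-methylated at rt with trimethyl orthoformate or MeOH and cat. BF3·OEt2. This vinylogous Fischer esterification puts the methyl on the oxygen next to the ring C–H, which is less hindered and thermodynamically preferred, and leaves the OH next to the side chain, so the product is 12.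

**Step 4.** The mixed anhydride 7 can acylate a second molecule (estolide oligomers) or lose acetic acid to the 2-enoic acid. The fallback masks the carboxyl group first; it sets out from 6 and comes back at 8. Acid 6 is benzylated (BnBr, KHCO3, DMF, rt) to benzyl (3R)-3-hydroxyhexadecanoate F7. F7 is acetylated (Ac2O, Et3N, cat. DMAP, CH2Cl2, 0 °C) to benzyl (3R)-3-acetoxyhexadecanoate F8. Hydrogenolysis of F8 (H2, Pd/C, EtOAc) gives 8.

## Further compounds

F1 | step 5 | 1,3-dioxoisoindolin-2-yl (3R)-3-acetoxyhexadecanoate | CCCCCCCCCCCCC[C@H](CC(=O)ON1C(=O)c2ccccc2C1=O)OC(C)=O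
F2 | step 5 | (2,3,5,6-tetramethoxyphenyl)lithium | [Li]c1c(OC)c(OC)cc(OC)c1OC
F3 | step 5 | (2,3,5,6-tetramethoxyphenyl)zinc chloride | Cl[Zn]c1c(OC)c(OC)cc(OC)c1OC
F4 | step 5 | (2R)-1-(2,3,5,6-tetramethoxyphenyl)pentadecan-2-yl acetate | CCCCCCCCCCCCC[C@H](Cc1c(OC)c(OC)cc(OC)c1OC)OC(C)=O
F5 | step 6 | bis[(3R)-3-acetoxyhexadecanoyl] peroxide | CCCCCCCCCCCCC[C@H](CC(=O)OOC(=O)C[C@@H](CCCCCCCCCCCCC)OC(C)=O)OC(C)=O
F6 | step 6 | 3-[(2R)-2-acetoxypentadecyl]-2,5-dihydroxy-1,4-benzoquinone | CCCCCCCCCCCCC[C@H](CC1=C(O)C(=O)C=C(O)C1=O)OC(C)=O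
F7 | step 4 | benzyl (3R)-3-hydroxyhexadecanoate | CCCCCCCCCCCCC[C@H](CC(=O)OCc1ccccc1)O
F8 | step 4 | benzyl (3R)-3-acetoxyhexadecanoate | CCCCCCCCCCCCC[C@H](CC(=O)OCc1ccccc1)OC(C)=O
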